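**Retrosynthetic overview** (germacrane locants: C1–C10 ten-membered carbocycle; C11–C13 α-methylene lactone unit on C7, closed to O on C8; C14 the CH2OH carbon on C10; C15 the butenolide carbonyl on C4, closed to O on C6)
1. Target 26 ⇐ PMB ether 25 ⇐ macrolactone 24 by a transannular ring-closing metathesis that forms C4=C5.
2. Enabling feature: C4=C5 belongs to both the butenolide (C4–C5–C6–O–C15) and the carbocycle, and the ester C15(=O)–O–C6 joins C4 to C5 through three atoms; cutting C4=C5 opens both bridges of the oxabicyclo[7.2.1]dodecadiene core to a monocyclic 11-membered lactone, whose closure is a five-membered RCM that also fixes the ring-trans geometry of C4=C5.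
3. 24 ⇐ seco acid 20 (macrolactonisation, C15 acid onto C6 OH) ⇐ bromobutenolide 16 + acrolein (Zn Barbier: C6–C7 bond, α-methylene-γ-lactone, C7; C6 then inverted).
4. 16 ⇐ RCM of the 2-(bromomethyl)acrylate of dienol 13 ⇐ asymmetric Morita–Baylis–Hillman (C3/C4/C15), Heck with allyl alcohol (C1–C3), Red-Al/iodine (C9=C10 geometry), asymmetric alkynylation of crotonaldehyde (C8).
5. Ring order: bromobutenolide (step 9) → α-methylene-γ-butyrolactone (step 10) → 11-membered lactone (step 13) → butenolide and ten-membered carbocycle together (step 16).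

Key step: step 16

Remarks on the chemistry: 1 is taken as a catalogue compound (otherwise one Williamson step from propargyl alcohol and 4-methoxybenzyl chloride). The antipodes of the ProPhenol ligand (step 1) and of the isocupreine-type catalyst (step 5) are those that give the 4S and 3S carbinols. The Barbier step is planned to give the C6 epimer, which step 11 inverts.

**Step 1**
Reactants: 1 4-methoxybenzyl propargyl ether; 2 (E)-but-2-enal
Product: 4 (4S,5E)-1-[(4-methoxybenzyl)oxy]hept-5-en-2-yn-4-ol, via methylzinc acetylide 3 (not isolated)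
Conditions: Me2Zn, ProPhenol (10 mol%), Ph3PO (20 mol%), toluene, 0 °C; then 2; aq. NH4Cl
Reagents that add atoms: none
Why: Zinc–ProPhenol-catalysed asymmetric alkynylation of an enal, in which the dinuclear zinc complex delivers the zinc acetylide to one carbonyl face in a 1,2-addition and sets the carbinol (later C8) as S.

**Step 2**
Reactants: 4 (4S,5E)-1-[(4-methoxybenzyl)oxy]hept-5-en-2-yn-4-ol
Product: 6 (2Z,4S,5E)-2-iodo-1-[(4-methoxybenzyl)oxy]hepta-2,5-dien-4-ol, via alkenylalanate 5 (not isolated)
Conditions: Red-Al, THF, 0 °C; then I2, −78 °C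
Reagents that add atoms: iodine, II
Why: Hydroxyl-directed trans-hydroalumination of the propargylic alcohol puts aluminium on the distal alkyne carbon in a five-membered alanate, and iodinolysis with retention gives the 2Z iodoalkene that fixes the later C9=C10 geometry.

**Step 3**
Reactants: 6 (2Z,4S,5E)-2-iodo-1-[(4-methoxybenzyl)oxy]hepta-2,5-dien-4-ol
Product: 7 (2Z,4S,5E)-2-iodo-1-[(4-methoxybenzyl)oxy]-4-[(triethylsilyl)oxy]hepta-2,5-diene
Conditions: TESCl, imidazole, CH2Cl2, 0 °C
Reagents that add atoms: chlorotriethylsilane, CC[Si](Cl)(CC)CC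
Why: Standard silylation protects the bis-allylic carbinol for the palladium- and amine-catalysed steps and leaves the stereocentre untouched.

**Step 4**
Reactants: 7 TES-protected iododiene; 8 prop-2-en-1-ol
Product: 9 (4E,6S,7E)-4-{[(4-methoxybenzyl)oxy]methyl}-6-[(triethylsilyl)oxy]nona-4,7-dienal
Conditions: Pd(OAc)2 (5 mol%), Bu4NCl, NaHCO3, DMF, 35 °C
Reagents that add atoms: none
Why: Heck reaction of an alkenyl iodide with allyl alcohol under phase-transfer (Jeffery) conditions, where carbopalladation at the terminal carbon, β-hydride elimination towards the carbinol and tautomerisation give the three-carbon aldehyde arm with retention of olefin geometry.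

**Step 5**
Reactants: 9 dienal; 10 1,1,1,3,3,3-hexafluoropropan-2-yl acrylate
Product: 11 1,1,1,3,3,3-hexafluoropropan-2-yl (3S,6E,8S,9E)-3-hydroxy-6-{[(4-methoxybenzyl)oxy]methyl}-2-methylidene-8-[(triethylsilyl)oxy]undeca-6,9-dienoate
Conditions: α-isocupreine (10 mol%), DMF, −55 °C
Reagents that add atoms: none
Why: Amine-catalysed asymmetric Morita–Baylis–Hillman reaction of an unbranched aliphatic aldehyde with the activated acrylate, in which the phenol-bearing quinine-derived catalyst organises the betaine–aldehyde adduct by hydrogen bonding and sets the new carbinol as 3S.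

**Step 6**
Reactants: 11 Morita–Baylis–Hillman adduct
Product: 12 1,1,1,3,3,3-hexafluoropropan-2-yl (3S,6E,8S,9E)-3-[(tert-butyldimethylsilyl)oxy]-6-{[(4-methoxybenzyl)oxy]methyl}-2-methylidene-8-[(triethylsilyl)oxy]undeca-6,9-dienoate
Conditions: TBSOTf, 2,6-lutidine, CH2Cl2, −78 °C
Reagents that add atoms: tert-butyldimethylsilyl triflate, CC(C)(C)[Si](C)(C)OS(=O)(=O)C(F)(F)F
Why: Silyl triflate with a hindered base silylates the secondary carbinol without touching the activated ester, and a silyl ether (unlike an acyloxy group) is no leaving group for SN2′ attack in later steps.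

**Step 7**
Reactants: 12 bis-silyl ether
Product: 13 1,1,1,3,3,3-hexafluoropropan-2-yl (3S,6E,8S,9E)-3-[(tert-butyldimethylsilyl)oxy]-8-hydroxy-6-{[(4-methoxybenzyl)oxy]methyl}-2-methylideneundeca-6,9-dienoate
Conditions: HF·pyridine, pyridine, THF, 0 °C
Reagents that add atoms: none
Why: Buffered HF·pyridine cleaves the more labile triethylsilyl ether selectively in the presence of the hindered secondary TBS ether and the PMB ether.

**Step 8**
Reactants: 13 dienol; 14 2-(bromomethyl)prop-2-enoic acid
Product: 15 1,1,1,3,3,3-hexafluoropropan-2-yl (3S,6E,8S,9E)-8-{[2-(bromomethyl)prop-2-enoyl]oxy}-3-[(tert-butyldimethylsilyl)oxy]-6-{[(4-methoxybenzyl)oxy]methyl}-2-methylideneundeca-6,9-dienoate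
Conditions: DCC, DMAP·TsOH (cat.), CH2Cl2, 0 °C
Reagents that add atoms: none
Why: Carbodiimide (Steglich-type) esterification acylates the carbinol oxygen with retention, the protonated DMAP salt limiting attack of the catalyst on the allylic bromide.

**Step 9**
Reactants: 15 bromomethylacrylate
Product: 16 1,1,1,3,3,3-hexafluoropropan-2-yl (3S,6E)-7-[(2R)-4-(bromomethyl)-5-oxo-2,5-dihydrofuran-2-yl]-3-[(tert-butyldimethylsilyl)oxy]-6-{[(4-methoxybenzyl)oxy]methyl}-2-methylidenehept-6-enoate
Conditions: Hoveyda–Grubbs II (5 mol%), CH2Cl2 (5 mM), 40 °C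
Reagents that add atoms: none
Why: Ring-closing metathesis in which the catalyst loads at the unhindered propenyl group (propene is lost) and closes onto the neighbouring 2-(bromomethyl)acrylate to the five-membered butenolide, the trisubstituted olefin and the remote α-branched acrylate being too hindered or too far away to compete.

**Step 10**
Reactants: 16 bromobutenolide; 17 prop-2-enal
Product: 18 1,1,1,3,3,3-hexafluoropropan-2-yl (3S,6E)-3-[(tert-butyldimethylsilyl)oxy]-7-{(2R,3R)-3-[(1S)-1-hydroxyprop-2-en-1-yl]-4-methylidene-5-oxooxolan-2-yl}-6-{[(4-methoxybenzyl)oxy]methyl}-2-methylidenehept-6-enoate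
Conditions: Zn dust, THF/sat. aq. NH4Cl, 0 °C to rt
Reagents that add atoms: none
Why: Zinc-mediated Barbier allylation, in which the allylzinc from the 3-(bromomethyl)butenolide adds to acrolein at its γ-carbon through a chair Zimmerman–Traxler transition state on the face anti to the C8 substituent (trans β,γ-lactone, sets C7) with the aldehyde vinyl group equatorial, which should give the 1S carbinol, the C6 epimer.

**Step 11**
Reactants: 18 Barbier alcohol
Product: 19 1,1,1,3,3,3-hexafluoropropan-2-yl (3S,6E)-3-[(tert-butyldimethylsilyl)oxy]-7-{(2R,3R)-3-[(1R)-1-(chloroacetoxy)prop-2-en-1-yl]-4-methylidene-5-oxooxolan-2-yl}-6-{[(4-methoxybenzyl)oxy]methyl}-2-methylidenehept-6-enoate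
Conditions: PPh3/DIAD (pre-mixed), ClCH2CO2H, toluene, −20 to 0 °C
Reagents that add atoms: chloroacetic acid, OC(=O)CCl
Why: Mitsunobu reaction in which chloroacetate displaces the oxyphosphonium of the secondary allylic alcohol by SN2 with inversion, setting C6 as in the target, the pre-formed betaine keeping free phosphine away from the α-methylene lactone.

**Step 12**
Reactants: 19 chloroacetate
Product: 20 (3S,6E)-3-[(tert-butyldimethylsilyl)oxy]-7-{(2R,3R)-3-[(1R)-1-hydroxyprop-2-en-1-yl]-4-methylidene-5-oxooxolan-2-yl}-6-{[(4-methoxybenzyl)oxy]methyl}-2-methylidenehept-6-enoic acid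
Conditions: LiOH, THF/H2O, 0 °C; then dil. HCl to pH 4
Reagents that add atoms: lithium hydroxide, [Li+].[OH-]
Why: Saponification cleaves the two activated esters (chloroacetate, hexafluoroisopropyl) well before the γ-lactone, which after the inversion is also the thermodynamically preferred trans lactone, so no translactonisation to O6 is expected.

**Step 13**
Reactants: 20 seco acid
Product: 21 (3S,6R,7R,8R,9E)-3-O-TBS-14-O-PMB 11-membered macrolactone (C15 carboxyl on O6; trans-fused at C7–C8 to the α-methylene-γ-butyrolactone; vinyl on C6; exocyclic methylene on C4)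
Conditions: MNBA, DMAP, CH2Cl2 (1 mM), rt, syringe-pump addition
Reagents that add atoms: none
Why: Shiina macrolactonisation (mixed anhydride, acyl transfer by DMAP) under high dilution closes the 11-membered lactone at the only free hydroxyl with retention at C6, the ring-cis C9=C10 olefin and the trans-fused lactone pre-organising the chain.

**Step 14**
Reactants: 21 TBS-protected macrolactone
Product: 22 (3S,6R,7R,8R,9E)-3-hydroxy-14-O-PMB macrolactone
Conditions: HF·pyridine, THF, 0 °C to rt
Reagents that add atoms: none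
Why: Fluoride cleavage of the TBS ether, to which the PMB ether and both lactones are stable.

**Step 15**
Reactants: 22 macrolactone carbinol; 23 2-methylpropanoyl chloride
Product: 24 (3S,6R,7R,8R,9E)-3-O-isobutyryl-14-O-PMB macrolactone
Conditions: pyridine, DMAP (cat.), CH2Cl2, 0 °C
Reagents that add atoms: none
Why: Acylation of the secondary allylic alcohol with the acid chloride installs the isobutyrate with retention at C3.

**Step 16**
Reactants: 24 macrolactone isobutyrate
Product: 25 14-O-(4-methoxybenzyl) ether of the target (3S,6R,7S,8R)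
Conditions: Hoveyda–Grubbs II (15 mol% in two portions), 2,6-dichlorobenzoquinone (cat.), toluene (1 mM), 90 °C, Ar sparge
Reagents that add atoms: none
Why: Ring-closing olefin metathesis: the ruthenium alkylidene loads at the only monosubstituted olefin (the vinyl group on C6), adds to the ester-conjugated C4 methylene through a ruthenacyclobutane and expels ethylene, leaving C4=C5. The closest known reaction type is the RCM of α-substituted acrylates of allylic alcohols to α-substituted butenolides, which has also been used to close strained germacranolide-type ten-membered rings. Two rings close at once: the butenolide as a five-membered RCM across the C15(=O)–O–C6 ester, and the ten-membered carbocycle as a transannular contraction of the 11-membered lactone (11 → 10 + 5). No stereocentre is formed; the C4=C5 geometry (C3 and C6 trans in the carbocycle) is dictated by the five-membered lactone, in which C15 and C6 must be cis. The step needs site selectivity among five olefins, which the substrate secures: the α-methylene lactone could only give a cyclobutene and the trisubstituted C9=C10 olefin only a cyclopentene trans-fused to the γ-lactone, so the butenolide is the only strain-free closure open to the C5 carbene. High dilution and ethylene removal suppress oligomerisation through the vinyl group.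

**Step 17**
Reactants: 25 PMB ether of the target
Product: 26 CNP0322767.4
Conditions: DDQ, CH2Cl2/pH 7 buffer, 0 °C
Reagents that add atoms: none
Why: Oxidative PMB cleavage (benzylic hydride abstraction by DDQ, hydrolysis of the oxocarbenium ion) frees the primary allylic alcohol without touching the lactones, the isobutyrate or the olefins.

**Compound list**
1 | 1-methoxy-4-[(prop-2-yn-1-yloxy)methyl]benzene | C#CCOCc1ccc(OC)cc1 | starting material
2 | (E)-but-2-enal | C/C=C/C=O | starting material
3 | methylzinc acetylide of 1 | C[Zn]C#CCOCc1ccc(OC)cc1 | intermediate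
4 | (4S,5E)-1-[(4-methoxybenzyl)oxy]hept-5-en-2-yn-4-ol | C/C=C/[C@H](O)C#CCOCc1ccc(OC)cc1 | intermediate
5 | sodium alkenylalanate (five-membered oxaaluminole from 4, Al on the carbon bearing CH2OPMB) | [Na+].COCCO[Al-]1(OCCOC)O[C@@H](/C=C/C)C=C1COCc2ccc(OC)cc2 | intermediate
6 | (2Z,4S,5E)-2-iodo-1-[(4-methoxybenzyl)oxy]hepta-2,5-dien-4-ol | O[C@@H](/C=C/C)/C=C(/COCc1ccc(OC)cc1)I | intermediate
7 | triethylsilyl ether of 6 | CC[Si](CC)(CC)O[C@@H](/C=C/C)/C=C(/COCc1ccc(OC)cc1)I | intermediate
8 | prop-2-en-1-ol | C=CCO | starting material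
9 | (4E,6S,7E)-4-{[(4-methoxybenzyl)oxy]methyl}-6-[(triethylsilyl)oxy]nona-4,7-dienal | CC[Si](CC)(CC)O[C@@H](/C=C/C)/C=C(/COCc1ccc(OC)cc1)CCC=O | intermediate
10 | 1,1,1,3,3,3-hexafluoropropan-2-yl acrylate | C=CC(=O)OC(C(F)(F)F)C(F)(F)F | starting material
11 | hexafluoroisopropyl (3S,6E,8S,9E)-3-hydroxy-6-(PMB-oxymethyl)-2-methylidene-8-(TES-oxy)undeca-6,9-dienoate | CC[Si](CC)(CC)O[C@@H](/C=C/C)/C=C(/COCc1ccc(OC)cc1)CC[C@H](O)C(=C)C(=O)OC(C(F)(F)F)C(F)(F)F | intermediate
12 | 3-O-TBS ether of 11 | CC[Si](CC)(CC)O[C@@H](/C=C/C)/C=C(/COCc1ccc(OC)cc1)CC[C@H](O[Si](C)(C)C(C)(C)C)C(=C)C(=O)OC(C(F)(F)F)C(F)(F)F | intermediate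
13 | 8-hydroxy compound (TES removed from 12) | O[C@@H](/C=C/C)/C=C(/COCc1ccc(OC)cc1)CC[C@H](O[Si](C)(C)C(C)(C)C)C(=C)C(=O)OC(C(F)(F)F)C(F)(F)F | intermediate
14 | 2-(bromomethyl)prop-2-enoic acid | C=C(CBr)C(=O)O | starting material
15 | 8-O-[2-(bromomethyl)acryloyl] ester of 13 | C=C(CBr)C(=O)O[C@@H](/C=C/C)/C=C(/COCc1ccc(OC)cc1)CC[C@H](O[Si](C)(C)C(C)(C)C)C(=C)C(=O)OC(C(F)(F)F)C(F)(F)F | intermediate
16 | (2R)-4-(bromomethyl)-5-oxo-2,5-dihydrofuran-2-yl compound (bromobutenolide) | O=C1O[C@H](/C=C(/COCc2ccc(OC)cc2)CC[C@H](O[Si](C)(C)C(C)(C)C)C(=C)C(=O)OC(C(F)(F)F)C(F)(F)F)C=C1CBr | intermediate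
17 | prop-2-enal | C=CC=O | starting material
18 | Barbier alcohol, oxolane (2R,3R), carbinol (1S) | C=C1C(=O)O[C@H](/C=C(/COCc2ccc(OC)cc2)CC[C@H](O[Si](C)(C)C(C)(C)C)C(=C)C(=O)OC(C(F)(F)F)C(F)(F)F)[C@H]1[C@@H](O)C=C | intermediate
19 | (1R)-chloroacetate | C=C1C(=O)O[C@H](/C=C(/COCc2ccc(OC)cc2)CC[C@H](O[Si](C)(C)C(C)(C)C)C(=C)C(=O)OC(C(F)(F)F)C(F)(F)F)[C@H]1[C@H](OC(=O)CCl)C=C | intermediate
20 | seco acid, carbinol (1R) | C=C1C(=O)O[C@H](/C=C(/COCc2ccc(OC)cc2)CC[C@H](O[Si](C)(C)C(C)(C)C)C(=C)C(=O)O)[C@H]1[C@H](O)C=C | intermediate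
21 | 3-O-TBS-14-O-PMB 11-membered macrolactone | C=C1C(=O)O[C@@H]2/C=C(/COCc3ccc(OC)cc3)CC[C@H](O[Si](C)(C)C(C)(C)C)C(=C)C(=O)O[C@H](C=C)[C@@H]12 | intermediate
22 | 3-hydroxy-14-O-PMB macrolactone | C=C1C(=O)O[C@@H]2/C=C(/COCc3ccc(OC)cc3)CC[C@H](O)C(=C)C(=O)O[C@H](C=C)[C@@H]12 | intermediate
23 | 2-methylpropanoyl chloride | CC(C)C(=O)Cl | starting material
24 | 3-O-isobutyryl-14-O-PMB macrolactone | C=C1C(=O)O[C@@H]2/C=C(/COCc3ccc(OC)cc3)CC[C@H](OC(=O)C(C)C)C(=C)C(=O)O[C@H](C=C)[C@@H]12 | intermediate
25 | 14-O-PMB ether of the target | C=C1C(=O)O[C@@H]2/C=C(/COCc3ccc(OC)cc3)CC[C@H](OC(=O)C(C)C)C4=C[C@@H](OC4=O)[C@@H]12 | intermediate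
26 | CNP0322767.4 (3S,6R,7S,8R) | C=C1C(=O)O[C@@H]2/C=C(/CO)CC[C@H](OC(=O)C(C)C)C3=C[C@@H](OC3=O)[C@@H]12 | target

**Totals**: 17 steps; longest linear sequence 17 steps (from 1 and 2).

**Steps most likely to fail**

Step 16 (key RCM). What may go wrong: the 11-membered lactone may not reach the s-cis ester conformer that brings the C5 carbene to the C4 methylene, so that oligomerisation through the vinyl group and olefin migration outrun ring closure. Fallback: the order of ester and olefin formation is reversed. Setting out from seco acid 20, RCM of the untethered triene (same catalyst, 1 mM) closes the ten-membered carbocycle first to the cyclodecadiene hydroxy acid F1. Only the isomer with the carboxyl cis to the C6 hydroxyl can lactonise; acid catalysis (CSA) with sensitised photo-equilibration of the enoic acid should funnel the material into the TBS-protected tricyclic dilactone F2. HF·pyridine then gives the C3 carbinol F3, and isobutyryl chloride/pyridine rejoins the route at 25.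

Step 13 (macrolactonisation). What may go wrong: intermolecular acylation (diolide and oligomer formation) may outpace closure of the strained 11-membered ring at the hindered C6 hydroxyl. Fallback: the alcohol is activated instead of the acid, which also makes steps 11 and 12 unnecessary. Setting out from Barbier alcohol 18, LiOH at 0 °C cleaves only the hexafluoroisopropyl ester to the C6-epimeric hydroxy acid F4. Mitsunobu macrolactonisation (PPh3, DIAD, toluene, high dilution) then closes the ring with inversion at C6 and rejoins the route at 21.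

Step 11 (Mitsunobu inversion). What may go wrong: allylic transposition (SN2′ attack of the carboxylate at the vinyl terminus) or elimination of the activated hydroxyl may compete with direct displacement at the hindered carbinol. Fallback: redox inversion. Setting out from 18, Dess–Martin oxidation gives the vinyl ketone F5. CBS reduction (catecholborane, −78 °C, oxazaborolidine antipode matched to the 1R carbinol) gives the allylic alcohol F6, and LiOH cleavage of the hexafluoroisopropyl ester rejoins the route at 20.

**Further compounds**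
F1 | step 16 | cyclodecadiene hydroxy acid (carboxyl cis to the C6 hydroxyl) | C=C1C(=O)O[C@@H]2/C=C(/COCc3ccc(OC)cc3)CC[C@H](O[Si](C)(C)C(C)(C)C)/C(C(=O)O)=C/[C@@H](O)[C@@H]12
F2 | step 16 | 3-O-TBS-14-O-PMB tricyclic dilactone | C=C1C(=O)O[C@@H]2/C=C(/COCc3ccc(OC)cc3)CC[C@H](O[Si](C)(C)C(C)(C)C)C4=C[C@@H](OC4=O)[C@@H]12
F3 | step 16 | 3-hydroxy-14-O-PMB tricyclic dilactone | C=C1C(=O)O[C@@H]2/C=C(/COCc3ccc(OC)cc3)CC[C@H](O)C4=C[C@@H](OC4=O)[C@@H]12
F4 | step 13 | C6-epimeric (1S) hydroxy acid | C=C1C(=O)O[C@H](/C=C(/COCc2ccc(OC)cc2)CC[C@H](O[Si](C)(C)C(C)(C)C)C(=C)C(=O)O)[C@H]1[C@@H](O)C=C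
F5 | step 11 | vinyl ketone | C=C1C(=O)O[C@H](/C=C(/COCc2ccc(OC)cc2)CC[C@H](O[Si](C)(C)C(C)(C)C)C(=C)C(=O)OC(C(F)(F)F)C(F)(F)F)[C@H]1C(=O)C=C
F6 | step 11 | (1R) allylic alcohol, hexafluoroisopropyl ester | C=C1C(=O)O[C@H](/C=C(/COCc2ccc(OC)cc2)CC[C@H](O[Si](C)(C)C(C)(C)C)C(=C)C(=O)OC(C(F)(F)F)C(F)(F)F)[C@H]1[C@H](O)C=C
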